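**Strategy.** The trans-decalin is disconnected across its ring-fusion bond C4a–C8a and the C1–C2 bond of cyclohexene ring A, which returns an open-chain (2E,4E,10E,12E)-tetraenal built from (S)-citronellal. An intramolecular inverse-electron-demand Diels–Alder reaction, with the dienal as diene and the near double bond of the terminal hexadienyl unit as dienophile, closes rings A and B in one operation and sets C1, C2, C4a and C8a under control of the C7 methyl group. It exploits the cyclohexene retron of ring A (C3=C4 next to the fusion atom C4a). The epimerised decalin aldehyde is then joined to a lithiated 2,4-dialkoxypyridine that already carries the silyl-protected epoxy-diol ring; oxidation and desilylation finish the pyridone.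

Key step: step 4

Remark on numbering: the decalin is numbered as an octahydronaphthalene (C1 propenyl, C2 acyl, C3=C4 with methyl on C4, C4a/C8a ring fusion, C7 methyl; ring A = C1–C4, C4a, C8a; ring B = C4a, C5–C8, C8a).
Remark on supply: diethyl (E)-crotylphosphonate 2 and the (R)-silyloxy enone 14 are treated as catalogue chemicals.

**Step 1**
Reactants: 1 (S)-citronellal; 2 diethyl [(2E)-but-2-en-1-yl]phosphonate
Product: 4 (2E,4E,7S)-7,11-dimethyldodeca-2,4,10-triene, via lithiated phosphonate 3 (not isolated)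
Conditions: 2, n-BuLi, THF, −78 °C; then 1, DMPU, −78 °C → rt
Reagents that add atoms: none
Why: Horner–Wadsworth–Emmons olefination of the aldehyde with the α-lithiated allylic phosphonate should form the new C=C bond E-selectively and keep the E crotyl geometry, giving the (E,E)-diene without touching the methyl-bearing stereocentre.

**Step 2**
Reactants: 4 (2E,4E,7S)-7,11-dimethyldodeca-2,4,10-triene
Product: 6 (2E,6S,8E,10E)-2,6-dimethyldodeca-2,8,10-trienal, via allylic alcohol 5 (not isolated)
Conditions: SeO2 (cat.), t-BuOOH, salicylic acid (cat.), CH2Cl2, 0 °C → rt; then MnO2, CH2Cl2, rt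
Reagents that add atoms: selenium dioxide O=[Se]=O; tert-butyl hydroperoxide CC(C)(C)OO
Why: The selenium dioxide allylic oxidation (ene reaction then [2,3]-shift) should pick the electron-rich trisubstituted alkene over the disubstituted diene and oxidise its E-methyl group, and MnO2 then converts the allylic alcohol into the (E)-enal.

**Step 3**
Reactants: 6 (2E,6S,8E,10E)-2,6-dimethyldodeca-2,8,10-trienal; 7 2-(triphenylphosphoranylidene)acetaldehyde
Product: 8 (2E,4E,8S,10E,12E)-4,8-dimethyltetradeca-2,4,10,12-tetraenal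
Conditions: toluene, 60 °C
Reagents that add atoms: none
Why: Wittig reaction of the stabilised formyl ylide with the enal should give the two-carbon-extended (E,E)-dienal, the stabilised ylide securing the E geometry of the new double bond.

**Step 4**
Reactants: 8 (2E,4E,8S,10E,12E)-4,8-dimethyltetradeca-2,4,10,12-tetraenal
Product: 9 (1R,2R,4aS,7S,8aR)-4,7-dimethyl-1-[(1E)-prop-1-en-1-yl]-1,2,4a,5,6,7,8,8a-octahydronaphthalene-2-carbaldehyde (trans-fused, formyl cis to propenyl)
Conditions: toluene (high dilution), BHT (cat.), 130 °C, sealed tube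
Reagents that add atoms: none
Why: A thermal, concerted but asynchronous inverse-electron-demand intramolecular Diels–Alder reaction: the electron-poor dienal (C2=C3–C4=C5 of 8) is the 4π partner and the C10=C11 bond, raised in energy by conjugation with C12=C13, the 2π partner, so that C5–C10 (the ring-fusion bond C4a–C8a) and C2–C11 (C2–C1) form in one step; the closest known reaction type is the thermal cyclisation of 1,3,9-decatrienes to octahydronaphthalenes. Ring B closes through the four-carbon tether in a chair-like six-membered array, and ring A is the cyclohexene made by the [4+2] addition itself. The ring fusion should come out trans because the tether-anti (propenyl-endo) transition state avoids the clash between the C4 methyl group of the diene and the tether that burdens the syn alternative, and it gains secondary overlap between the propenyl π bond and the dienal. The absolute sense at C4a and C8a is set by the tether methyl group, which stays equatorial in the chair; the E dienophile fixes the propenyl group at C1 trans to C8, and the E,E diene places the formyl group at C2 cis to the propenyl group (corrected in step 5). The step needs periselectivity over the alternative [4+2] mode, in which the hexadienyl unit is the diene and C4=C5 the dienophile; that mode shares the first bond (C5–C10) but must then build a quaternary carbon at the methyl-bearing C4, which should disfavour it.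

**Step 5**
Reactants: 9 (1R,2R,4aS,7S,8aR)-aldehyde from step 4
Product: 10 (1R,2S,4aS,7S,8aR)-4,7-dimethyl-1-[(1E)-prop-1-en-1-yl]-1,2,4a,5,6,7,8,8a-octahydronaphthalene-2-carbaldehyde (formyl trans to propenyl, all ring substituents equatorial)
Conditions: DBU (cat.), CH2Cl2, rt
Reagents that add atoms: none
Why: Base-mediated epimerisation through the dienolate, which is reprotonated kinetically at the α-carbon so the alkene stays in the β,γ-position, should move the material towards the thermodynamically preferred aldehyde with the pseudo-equatorial formyl group, which sets C2 as in the target (the minor epimer is recycled).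

**Step 6**
Reactants: 11 5-bromo-2,4-dichloropyridine
Product: 13 5-bromo-2,4-bis[2-(trimethylsilyl)ethoxy]pyridine, via monoether 12 (not isolated)
Conditions: Me3SiCH2CH2OH, NaH, DMF, 0 → 80 °C
Reagents that add atoms: 2-(trimethylsilyl)ethanol C[Si](C)(C)CCO
Why: Two nucleophilic aromatic substitutions by the alkoxide, first at the more activated C4 chloride and then at C2 on heating, should install both oxygens of the later pyridone as fluoride-labile ethers while the C5 bromide, meta to nitrogen, stays in place.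

**Step 7**
Reactants: 13 5-bromo-2,4-bis[2-(trimethylsilyl)ethoxy]pyridine; 14 (4R)-4-[(tert-butyldimethylsilyl)oxy]cyclohex-2-en-1-one
Product: 16 (1S,4R)-1-{4,6-bis[2-(trimethylsilyl)ethoxy]pyridin-3-yl}-4-[(tert-butyldimethylsilyl)oxy]cyclohex-2-en-1-ol (the two oxygens cis), via aryllithium 15 (not isolated)
Conditions: 13, n-BuLi, THF, −78 °C; then 14, −78 °C; H2O quench
Reagents that add atoms: none
Why: Bromine–lithium exchange followed by 1,2-addition of the aryllithium to the enone carbonyl, expected on the face anti to the C4 silyloxy group as is usual for 4-silyloxycyclohexenones, should set the tertiary carbinol centre with the hydroxyl cis to the silyloxy group.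

**Step 8**
Reactants: 16 tertiary allylic alcohol from step 7
Product: 17 5-{(1S,4R)-4-[(tert-butyldimethylsilyl)oxy]-1-[(triethylsilyl)oxy]cyclohex-2-en-1-yl}-2,4-bis[2-(trimethylsilyl)ethoxy]pyridine
Conditions: Et3SiOTf, 2,6-lutidine, CH2Cl2, −78 → 0 °C
Reagents that add atoms: triethylsilyl trifluoromethanesulfonate CC[Si](CC)(CC)OS(=O)(=O)C(F)(F)F
Why: Silylation of the hindered tertiary alcohol with the silyl triflate protects the ionisation-prone carbinol and puts a second bulky silyloxy group on the same ring face as the first.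

**Step 9**
Reactants: 17 bis-silyl ether from step 8
Product: 18 cis-diol of 17 (3-aryl-6-[(tert-butyldimethylsilyl)oxy]-3-[(triethylsilyl)oxy]cyclohexane-1,2-diol, both new hydroxyls on the face opposite to the two silyloxy groups)
Conditions: OsO4 (cat.), NMO, acetone/H2O, rt
Reagents that add atoms: osmium tetroxide O=[Os](=O)(=O)=O; N-methylmorpholine N-oxide C[N+]1([O-])CCOCC1
Why: Catalytic dihydroxylation (Upjohn conditions) leaves the pyridine nitrogen unoxidised and should add anti to both allylic silyloxy groups, the usual preference of OsO4 with allylic ethers, reinforced here because both groups shield the same face.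

**Step 10**
Reactants: 18 cis-diol from step 9
Product: 22 5-{5-[(tert-butyldimethylsilyl)oxy]-2-[(triethylsilyl)oxy]-7-oxabicyclo[4.1.0]heptan-2-yl}-2,4-bis[2-(trimethylsilyl)ethoxy]pyridine (oxirane anti to both silyloxy groups), via cyclic orthoacetate 19 (not isolated), via bromo acetate 20 (not isolated), via bromohydrin 21 (not isolated)
Conditions: MeC(OMe)3, PPTS (cat.), CH2Cl2, rt; AcBr, CH2Cl2, 0 °C; K2CO3, MeOH, rt
Reagents that add atoms: none
Why: The one-pot cis-diol to epoxide conversion (Kolb–Sharpless procedure) opens the acetoxonium ion with bromide with inversion and then closes the ring by a second inversion at the same carbon, so the oxirane should end up on the face the diol occupied, anti to both silyloxy groups.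

**Step 11**
Reactants: 22 epoxide from step 10; 10 (1R,2S,4aS,7S,8aR)-decalin aldehyde
Product: 24 secondary carbinol {2,4-bis[2-(trimethylsilyl)ethoxy]-5-(epoxy-bis-silyloxycyclohexyl)pyridin-3-yl}(decalin-2-yl)methanol (mixture at the carbinol carbon), via 3-lithiopyridine 23 (not isolated)
Conditions: 22, t-BuLi, THF, −78 °C; then 10, −78 → −40 °C; H2O quench
Reagents that add atoms: none
Why: Directed ortho-metalation at C3, the position flanked by both alkoxy groups, followed by 1,2-addition to the aldehyde joins the two halves at low temperature, where the epoxide and silyl ethers should survive; the new carbinol centre is removed in step 12.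

**Step 12**
Reactants: 24 carbinol from step 11
Product: 25 aryl ketone {2,4-bis[2-(trimethylsilyl)ethoxy]-5-(epoxy-bis-silyloxycyclohexyl)pyridin-3-yl}[(1R,2S,4aS,7S,8aR)-4,7-dimethyl-1-[(1E)-prop-1-en-1-yl]-1,2,4a,5,6,7,8,8a-octahydronaphthalen-2-yl]methanone
Conditions: Dess–Martin periodinane, pyridine, CH2Cl2, 0 °C → rt
Reagents that add atoms: none
Why: Buffered Dess–Martin oxidation of the secondary alcohol gives the ketone under non-basic, non-acidic conditions that should leave the epimerisable C2 centre, the β,γ-alkene, the epoxide and the silyl ethers unchanged.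

**Step 13**
Reactants: 25 ketone from step 12
Product: 26 3-{[(1R,2S,4aS,7S,8aR)-4,7-dimethyl-1-[(1E)-prop-1-en-1-yl]-1,2,4a,5,6,7,8,8a-octahydronaphthalen-2-yl]carbonyl}-5-[(1S,2R,5R,6S)-2,5-dihydroxy-7-oxabicyclo[4.1.0]heptan-2-yl]-4-hydroxypyridin-2(1H)-one (target)
Conditions: Bu4NF, AcOH, THF, 0 °C → rt
Reagents that add atoms: none
Why: Fluoride should cleave both silyl ethers and trigger β-elimination of the two 2-(trimethylsilyl)ethyl ethers to unmask the 4-hydroxy-2-pyridone, while the acetic acid buffer keeps alkoxides from forming next to the epoxide and so guards against epoxide migration.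

**Compound list**
1 | (S)-citronellal, (3S)-3,7-dimethyloct-6-enal | O=CC[C@@H](C)CCC=C(C)C | starting material
2 | diethyl [(2E)-but-2-en-1-yl]phosphonate | CCOP(=O)(C/C=C/C)OCC | starting material
3 | α-lithiated phosphonate (lithium salt of 2) | CCOP(=O)(OCC)C([Li])/C=C/C | intermediate
4 | (2E,4E,7S)-7,11-dimethyldodeca-2,4,10-triene | C/C=C/C=C/C[C@@H](C)CCC=C(C)C | intermediate
5 | (2E,6S,8E,10E)-2,6-dimethyldodeca-2,8,10-trien-1-ol | C/C=C/C=C/C[C@@H](C)CC/C=C(\C)CO | intermediate
6 | (2E,6S,8E,10E)-2,6-dimethyldodeca-2,8,10-trienal | C/C=C/C=C/C[C@@H](C)CC/C=C(\C)C=O | intermediate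
7 | 2-(triphenylphosphoranylidene)acetaldehyde | O=CC=P(c1ccccc1)(c1ccccc1)c1ccccc1 | starting material
8 | (2E,4E,8S,10E,12E)-4,8-dimethyltetradeca-2,4,10,12-tetraenal | C/C=C/C=C/C[C@@H](C)CC/C=C(C)/C=C/C=O | intermediate
9 | (1R,2R,4aS,7S,8aR)-4,7-dimethyl-1-[(1E)-prop-1-en-1-yl]-1,2,4a,5,6,7,8,8a-octahydronaphthalene-2-carbaldehyde (formyl cis to propenyl) | C/C=C/[C@@H]1[C@H]2C[C@@H](C)CC[C@@H]2C(C)=C[C@@H]1C=O | intermediate
10 | (1R,2S,4aS,7S,8aR)-4,7-dimethyl-1-[(1E)-prop-1-en-1-yl]-1,2,4a,5,6,7,8,8a-octahydronaphthalene-2-carbaldehyde (formyl trans to propenyl) | C/C=C/[C@@H]1[C@H]2C[C@@H](C)CC[C@@H]2C(C)=C[C@H]1C=O | intermediate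
11 | 5-bromo-2,4-dichloropyridine | Clc1cc(Cl)c(Br)cn1 | starting material
12 | 5-bromo-2-chloro-4-[2-(trimethylsilyl)ethoxy]pyridine | C[Si](C)(C)CCOc1cc(Cl)ncc1Br | intermediate
13 | 5-bromo-2,4-bis[2-(trimethylsilyl)ethoxy]pyridine | C[Si](C)(C)CCOc1cc(OCC[Si](C)(C)C)c(Br)cn1 | intermediate
14 | (4R)-4-[(tert-butyldimethylsilyl)oxy]cyclohex-2-en-1-one | O=C1C=C[C@H](O[Si](C)(C)C(C)(C)C)CC1 | starting material
15 | {4,6-bis[2-(trimethylsilyl)ethoxy]pyridin-3-yl}lithium | [Li]c1cnc(OCC[Si](C)(C)C)cc1OCC[Si](C)(C)C | intermediate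
16 | (1S,4R)-1-{4,6-bis[2-(trimethylsilyl)ethoxy]pyridin-3-yl}-4-[(tert-butyldimethylsilyl)oxy]cyclohex-2-en-1-ol | C[Si](C)(C)CCOc1cc(OCC[Si](C)(C)C)c(cn1)[C@]2(O)CC[C@@H](O[Si](C)(C)C(C)(C)C)C=C2 | intermediate
17 | triethylsilyl ether of 16 | C[Si](C)(C)CCOc1cc(OCC[Si](C)(C)C)c(cn1)[C@]2(O[Si](CC)(CC)CC)CC[C@@H](O[Si](C)(C)C(C)(C)C)C=C2 | intermediate
18 | cis-diol of 17 (hydroxyls anti to both silyloxy groups) | C[Si](C)(C)CCOc1cc(OCC[Si](C)(C)C)c(cn1)[C@]2(O[Si](CC)(CC)CC)CC[C@@H](O[Si](C)(C)C(C)(C)C)[C@H](O)[C@@H]2O | intermediate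
19 | cyclic methyl orthoacetate of 18 (mixture at the orthoester carbon) | C[Si](C)(C)CCOc1cc(OCC[Si](C)(C)C)c(cn1)[C@]2(O[Si](CC)(CC)CC)CC[C@@H](O[Si](C)(C)C(C)(C)C)[C@@H]3OC(C)(OC)O[C@@H]32 | intermediate
20 | trans bromo acetate (bromide next to the CH–OTBS carbon, acetate next to the quaternary carbon) | C[Si](C)(C)CCOc1cc(OCC[Si](C)(C)C)c(cn1)[C@]2(O[Si](CC)(CC)CC)CC[C@@H](O[Si](C)(C)C(C)(C)C)[C@@H](Br)[C@@H]2OC(C)=O | intermediate
21 | trans bromohydrin from 20 | C[Si](C)(C)CCOc1cc(OCC[Si](C)(C)C)c(cn1)[C@]2(O[Si](CC)(CC)CC)CC[C@@H](O[Si](C)(C)C(C)(C)C)[C@@H](Br)[C@@H]2O | intermediate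
22 | 5-{5-[(tert-butyldimethylsilyl)oxy]-2-[(triethylsilyl)oxy]-7-oxabicyclo[4.1.0]heptan-2-yl}-2,4-bis[2-(trimethylsilyl)ethoxy]pyridine (oxirane anti to both silyloxy groups) | C[Si](C)(C)CCOc1cc(OCC[Si](C)(C)C)c(cn1)[C@]2(O[Si](CC)(CC)CC)CC[C@@H](O[Si](C)(C)C(C)(C)C)[C@@H]3O[C@@H]32 | intermediate
23 | 3-lithio derivative of 22 | [Li]c1c(OCC[Si](C)(C)C)ncc([C@]2(O[Si](CC)(CC)CC)CC[C@@H](O[Si](C)(C)C(C)(C)C)[C@@H]3O[C@@H]32)c1OCC[Si](C)(C)C | intermediate
24 | secondary carbinol from 23 and 10 (mixture at the carbinol carbon) | C/C=C/[C@@H]1[C@H]2C[C@@H](C)CC[C@@H]2C(C)=C[C@H]1C(O)c1c(OCC[Si](C)(C)C)c([C@]2(O[Si](CC)(CC)CC)CC[C@@H](O[Si](C)(C)C(C)(C)C)[C@@H]3O[C@@H]32)cnc1OCC[Si](C)(C)C | intermediate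
25 | fully protected aryl ketone | C/C=C/[C@@H]1[C@H]2C[C@@H](C)CC[C@@H]2C(C)=C[C@H]1C(=O)c1c(OCC[Si](C)(C)C)c([C@]2(O[Si](CC)(CC)CC)CC[C@@H](O[Si](C)(C)C(C)(C)C)[C@@H]3O[C@@H]32)cnc1OCC[Si](C)(C)C | intermediate
26 | CNP0494338.1 | C/C=C/[C@@H]1[C@H]2C[C@@H](C)CC[C@@H]2C(C)=C[C@H]1C(=O)c1c(O)c([C@]2(O)CC[C@@H](O)[C@@H]3O[C@@H]32)c[nH]c1=O | target

**Step count.** 13 steps in total. The longest linear sequence is 8 steps (steps 1–5 and 11–13 from 1; equally steps 6–13 from 11).

**Steps most likely to fail**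

Step 4. The cycloaddition may lose periselectivity: the hexadienyl unit can act as the diene towards the C4=C5 bond, a mode that starts with the same C5–C10 bond, and the trans ring fusion may also erode. The fallback reverses the polarity so that only one [4+2] mode exists; it sets out from 1 and returns at 9.
- Horner–Wadsworth–Emmons reaction of 1 with triethyl phosphonoacetate (NaH, THF) would give ethyl (2E,5S)-5,9-dimethyldeca-2,8-dienoate F1.
- SeO2/t-BuOOH and then MnO2 would give the enal ethyl (2E,5S,8E)-5,9-dimethyl-10-oxodeca-2,8-dienoate F2.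
- Wittig reaction with 7 would give the dienal ethyl (2E,5S,8E,10E)-5,9-dimethyl-12-oxododeca-2,8,10-trienoate F3.
- Luche reduction (NaBH4, CeCl3, MeOH) would give the dienol ethyl (2E,5S,8E,10E)-12-hydroxy-5,9-dimethyldodeca-2,8,10-trienoate F4, and TBSCl/imidazole its silyl ether ethyl (2E,5S,8E,10E)-12-[(tert-butyldimethylsilyl)oxy]-5,9-dimethyldodeca-2,8,10-trienoate F5.
- A normal-demand intramolecular Diels–Alder reaction promoted by Me2AlCl (CH2Cl2, −78 → −20 °C), with the ester endo, should give the trans-fused ethyl 2-{[(tert-butyldimethylsilyl)oxy]methyl}-4,7-dimethyl-1,2,4a,5,6,7,8,8a-octahydronaphthalene-1-carboxylate F6, which has the same relative configuration as 9.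
- i-Bu2AlH (CH2Cl2, −78 °C) would give the 1-carbaldehyde F7.
- Takai–Utimoto ethylidenation (CrCl2, CH3CHI2, THF) would give the (E)-propenyl silyl ether F8.
- Bu4NF would give the primary alcohol [4,7-dimethyl-1-(prop-1-enyl)octahydronaphthalen-2-yl]methanol F9, and Dess–Martin oxidation gives 9.

Step 7. The aryllithium may attack the enone on the face syn to the silyloxy group, which would give the trans-1,4 isomer. The fallback sets the relative configuration by SN2 inversion instead; it sets out from 13 and returns at 16.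
- The same exchange and addition would be run with the enantiomeric enone (4S)-4-[(tert-butyldimethylsilyl)oxy]cyclohex-2-en-1-one F10, so that the syn adduct, the trans-1,4 alcohol (1S,4S)-1-aryl-4-[(tert-butyldimethylsilyl)oxy]cyclohex-2-en-1-ol F11, has the required carbinol configuration.
- Bu4NF would give the trans-diol (1S,4S)-1-arylcyclohex-2-ene-1,4-diol F12.
- Mitsunobu reaction of the secondary allylic hydroxyl (4-nitrobenzoic acid, PPh3, DIAD) would give the inverted ester (1R,4S)-4-aryl-4-hydroxycyclohex-2-en-1-yl 4-nitrobenzoate F13.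
- K2CO3/MeOH would give the cis-diol (1S,4R)-1-arylcyclohex-2-ene-1,4-diol F14, and selective silylation of the secondary hydroxyl (TBSCl, imidazole) gives 16.

Step 10. The acid bromide stage may strip the tertiary triethylsilyl ether or attack the pyridyl ethers, or the hindered acetoxonium ion may fail to open. The fallback replaces the diol route by direct oxygen transfer; it sets out from 17 and returns at 22.
- Excess dimethyldioxirane (acetone, 0 °C → rt) should epoxidise the alkene from the same unshielded face and also oxidise the pyridine nitrogen, giving the epoxide N-oxide 5-{5-[(tert-butyldimethylsilyl)oxy]-2-[(triethylsilyl)oxy]-7-oxabicyclo[4.1.0]heptan-2-yl}-2,4-bis[2-(trimethylsilyl)ethoxy]pyridine 1-oxide F15.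
- Chemoselective N-deoxygenation with bis(pinacolato)diboron (MeCN, 70 °C) gives 22.

**Further compounds**
F1 | step 4 | ethyl (2E,5S)-5,9-dimethyldeca-2,8-dienoate | CCOC(=O)/C=C/C[C@@H](C)CCC=C(C)C
F2 | step 4 | ethyl (2E,5S,8E)-5,9-dimethyl-10-oxodeca-2,8-dienoate | CCOC(=O)/C=C/C[C@@H](C)CC/C=C(\C)C=O
F3 | step 4 | ethyl (2E,5S,8E,10E)-5,9-dimethyl-12-oxododeca-2,8,10-trienoate | CCOC(=O)/C=C/C[C@@H](C)CC/C=C(C)/C=C/C=O
F4 | step 4 | ethyl (2E,5S,8E,10E)-12-hydroxy-5,9-dimethyldodeca-2,8,10-trienoate | CCOC(=O)/C=C/C[C@@H](C)CC/C=C(C)/C=C/CO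
F5 | step 4 | ethyl (2E,5S,8E,10E)-12-[(tert-butyldimethylsilyl)oxy]-5,9-dimethyldodeca-2,8,10-trienoate | CCOC(=O)/C=C/C[C@@H](C)CC/C=C(C)/C=C/CO[Si](C)(C)C(C)(C)C
F6 | step 4 | ethyl 2-{[(tert-butyldimethylsilyl)oxy]methyl}-4,7-dimethyl-1,2,4a,5,6,7,8,8a-octahydronaphthalene-1-carboxylate (trans-fused, ester cis to silyloxymethyl) | CCOC(=O)[C@@H]1[C@H]2C[C@@H](C)CC[C@@H]2C(C)=C[C@@H]1CO[Si](C)(C)C(C)(C)C
F7 | step 4 | 2-{[(tert-butyldimethylsilyl)oxy]methyl}-4,7-dimethyl-1,2,4a,5,6,7,8,8a-octahydronaphthalene-1-carbaldehyde | O=C[C@@H]1[C@H]2C[C@@H](C)CC[C@@H]2C(C)=C[C@@H]1CO[Si](C)(C)C(C)(C)C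
F8 | step 4 | tert-butyl{[4,7-dimethyl-1-[(1E)-prop-1-en-1-yl]-1,2,4a,5,6,7,8,8a-octahydronaphthalen-2-yl]methoxy}dimethylsilane | C/C=C/[C@@H]1[C@H]2C[C@@H](C)CC[C@@H]2C(C)=C[C@@H]1CO[Si](C)(C)C(C)(C)C
F9 | step 4 | [4,7-dimethyl-1-[(1E)-prop-1-en-1-yl]-1,2,4a,5,6,7,8,8a-octahydronaphthalen-2-yl]methanol | C/C=C/[C@@H]1[C@H]2C[C@@H](C)CC[C@@H]2C(C)=C[C@@H]1CO
F10 | step 7 | (4S)-4-[(tert-butyldimethylsilyl)oxy]cyclohex-2-en-1-one | O=C1C=C[C@@H](O[Si](C)(C)C(C)(C)C)CC1
F11 | step 7 | (1S,4S)-1-{4,6-bis[2-(trimethylsilyl)ethoxy]pyridin-3-yl}-4-[(tert-butyldimethylsilyl)oxy]cyclohex-2-en-1-ol | C[Si](C)(C)CCOc1cc(OCC[Si](C)(C)C)c(cn1)[C@]2(O)CC[C@H](O[Si](C)(C)C(C)(C)C)C=C2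
F12 | step 7 | (1S,4S)-1-{4,6-bis[2-(trimethylsilyl)ethoxy]pyridin-3-yl}cyclohex-2-ene-1,4-diol | C[Si](C)(C)CCOc1cc(OCC[Si](C)(C)C)c(cn1)[C@]2(O)CC[C@H](O)C=C2
F13 | step 7 | (1R,4S)-4-{4,6-bis[2-(trimethylsilyl)ethoxy]pyridin-3-yl}-4-hydroxycyclohex-2-en-1-yl 4-nitrobenzoate | C[Si](C)(C)CCOc1cc(OCC[Si](C)(C)C)c(cn1)[C@]2(O)CC[C@@H](OC(=O)c3ccc(cc3)[N+](=O)[O-])C=C2
F14 | step 7 | (1S,4R)-1-{4,6-bis[2-(trimethylsilyl)ethoxy]pyridin-3-yl}cyclohex-2-ene-1,4-diol | C[Si](C)(C)CCOc1cc(OCC[Si](C)(C)C)c(cn1)[C@]2(O)CC[C@@H](O)C=C2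
F15 | step 10 | 5-{5-[(tert-butyldimethylsilyl)oxy]-2-[(triethylsilyl)oxy]-7-oxabicyclo[4.1.0]heptan-2-yl}-2,4-bis[2-(trimethylsilyl)ethoxy]pyridine 1-oxide | C[Si](C)(C)CCOc1cc(OCC[Si](C)(C)C)c(c[n+]1[O-])[C@]2(O[Si](CC)(CC)CC)CC[C@@H](O[Si](C)(C)C(C)(C)C)[C@@H]3O[C@@H]32
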